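Everything rests on opening pyranone ring C at three bonds. Its C4 carbonyl is flanked by C4a of ring A and by C3, and O1 ties C8a to C2. C4 is therefore latent carbon monoxide, C4a/O1 a latent ortho-iodophenol, and C2–C3 the triple bond of a ring B arylacetylene. One palladium-catalysed carbonylative annulation in diethylamine forges C4a–C4, C4–C3 and O1–C2 and delivers the complete flavone. The precursors are a phloroglucinol-derived iodophenol with O5 and O7 as methoxymethyl (MOM) ethers, and an alkyne with O4' as MOM ether and O3' as benzyl ether. After C3 hydroxylation, acid frees the hydroxyls to be sulfated. The chelated 5-OH resists sulfation, and O3' is unmasked last.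

Key step: step 6

Assumption: the target is taken as the free tris(hydrogen sulfate) exactly as drawn; because aryl hydrogen sulfates hydrolyse under their own acidity, the esters are carried as triethylammonium salts and protonated only in the final operation.

Abbreviations: MOM = methoxymethyl, Bn = benzyl, NIS = N-iodosuccinimide, DMDO = dimethyldioxirane, dppf = 1,1'-bis(diphenylphosphino)ferrocene, DMA = N,N-dimethylacetamide.

Step 1
Reactants: 1 phloroglucinol (benzene-1,3,5-triol, anhydrous)
Product: 2 3,5-bis(methoxymethoxy)phenol
Conditions: MOMCl (2.0 equiv), K2CO3 (2.2 equiv), acetone, 0 °C to rt; chromatography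
Reagents that add atoms: chloromethyl methyl ether (MOMCl), COCCl
Why: Williamson-type O-alkylation with the hard chloromethyl ether goes at oxygen, and since the three hydroxyls of 1 are equivalent, two equivalents of reagent should make the bis-ether the main member of a mono/bis/tris set that differs enough in polarity for chromatography, the other members being recyclable to 1 with acid.

Step 2
Reactants: 2 3,5-bis(methoxymethoxy)phenol
Product: 3 2-iodo-3,5-bis(methoxymethoxy)phenol
Conditions: NIS (1.0 equiv), CH2Cl2, −20 to 0 °C, dark
Reagents that add atoms: N-iodosuccinimide, O=C1CCC(=O)N1I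
Why: Electrophilic aromatic iodination of a ring activated by three oxygens should take one of the two equivalent positions next to the free hydroxyl in preference to C4, which is walled in by two MOM ethers and lacks hydrogen-bond delivery of NIS by the phenol, while one equivalent at low temperature guards against di-iodination.

Step 3
Reactants: 4 3,4-dihydroxybenzaldehyde
Product: 5 3-hydroxy-4-(methoxymethoxy)benzaldehyde
Conditions: MOMCl (1.05 equiv), K2CO3 (1.1 equiv), acetone, 0 °C to rt
Reagents that add atoms: chloromethyl methyl ether (MOMCl), COCCl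
Why: Regioselective Williamson etherification, in which the 4-OH para to the formyl group is clearly the more acidic, so one equivalent of weak base forms only the 4-phenoxide and the single equivalent of MOMCl is taken up there.

Step 4
Reactants: 5 3-hydroxy-4-(methoxymethoxy)benzaldehyde
Product: 6 3-(benzyloxy)-4-(methoxymethoxy)benzaldehyde
Conditions: BnBr (1.2 equiv), K2CO3 (1.5 equiv), DMF, rt
Reagents that add atoms: benzyl bromide, BrCc1ccccc1
Why: Plain Williamson benzylation of the only remaining phenol, with the aldehyde and the MOM acetal inert to carbonate.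

Step 5
Reactants: 6 3-(benzyloxy)-4-(methoxymethoxy)benzaldehyde
Product: 7 2-(benzyloxy)-4-ethynyl-1-(methoxymethoxy)benzene
Conditions: dimethyl (1-diazo-2-oxopropyl)phosphonate (1.3 equiv), K2CO3 (2 equiv), MeOH, rt
Reagents that add atoms: dimethyl (1-diazo-2-oxopropyl)phosphonate (Ohira–Bestmann reagent), COP(=O)(OC)C(=[N+]=[N-])C(C)=O
Why: Ohira–Bestmann variant of the Seyferth–Gilbert homologation, in which methanolysis frees the diazomethylphosphonate anion, this olefinates the non-enolisable aldehyde, and loss of nitrogen with a 1,2-hydrogen shift gives the terminal alkyne under conditions that leave both ethers alone.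

Step 6
Reactants: 3 2-iodo-3,5-bis(methoxymethoxy)phenol; 7 2-(benzyloxy)-4-ethynyl-1-(methoxymethoxy)benzene (1.2 equiv); 8 carbon monoxide
Product: 11 2-[3-(benzyloxy)-4-(methoxymethoxy)phenyl]-5,7-bis(methoxymethoxy)chromen-4-one, via ortho-hydroxyaryl ynone 9 (not isolated), via diethylamino enaminone 10 (not isolated)
Conditions: PdCl2(dppf) (5 mol %), CO (20 bar), Et2NH (solvent), 120 °C, autoclave, no copper salt
Reagents that add atoms: carbon monoxide (compound 8), [C-]#[O+]; diethylamine, CCNCC (its atoms appear in 10 only and leave again)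
Why: PdCl2(dppf) is reduced in the amine/CO medium to zerovalent palladium, which adds oxidatively to the aryl iodide of 3; migratory insertion of CO gives an acylpalladium species that takes up the amine-deprotonated alkyne 7 and reductively eliminates ynone 9, setting C4a–C4 and C4–C3. The solvent amine then adds to 9 in aza-Michael fashion, and in the β-amino enone 10 the neighbouring hydroxyl displaces the amino group at C2 by a 6-endo-trig addition–elimination, which sets O1–C2 and closes ring C. The closest known reaction type is the carbonylative Sonogashira coupling–annulation of ortho-iodophenols with terminal arylacetylenes to flavones in a secondary amine. No stereocentre is created. The step must avoid 5-exo-dig closure to an aurone, and it does so because amine addition makes the carbon next to the carbonyl nucleophilic and leaves C2 as the only acceptor site. It must also take up CO before the alkyne and keep the acyl group from the amine: copper-free conditions, CO pressure and the wide-bite-angle dppf favour insertion over direct coupling, the two ortho oxygens of 3 shield the acyl carbon from bulky diethylamine, and the single free hydroxyl of 3 fixes which oxygen becomes O1.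

Step 7
Reactants: 11 2-[3-(benzyloxy)-4-(methoxymethoxy)phenyl]-5,7-bis(methoxymethoxy)chromen-4-one
Product: 13 2-[3-(benzyloxy)-4-(methoxymethoxy)phenyl]-3-hydroxy-5,7-bis(methoxymethoxy)chromen-4-one, via racemic flavone 2,3-epoxide 12 (not isolated)
Conditions: DMDO (acetone solution, 2 equiv), CH2Cl2, 0 °C; evaporate; p-TsOH·H2O (cat.), CH2Cl2, rt
Reagents that add atoms: dimethyldioxirane, CC1(C)OO1
Why: Epoxidation of the enol-ether-like C2=C3 bond by neutral DMDO, followed by acid-catalysed opening at C2 (cation stabilised by O1 and ring B) and loss of H3, is the established flavone-to-flavonol oxidation, and the two transient stereocentres of cis-fused racemic 12 are erased when the C2=C3 bond is re-formed.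

Step 8
Reactants: 13 2-[3-(benzyloxy)-4-(methoxymethoxy)phenyl]-3-hydroxy-5,7-bis(methoxymethoxy)chromen-4-one
Product: 14 2-[3-(benzyloxy)-4-hydroxyphenyl]-3,5,7-trihydroxychromen-4-one (3'-O-benzylquercetin)
Conditions: HCl (2 M in MeOH), 50 °C; precipitate with water
Reagents that add atoms: none
Why: Acid-catalysed acetal exchange with methanol removes all three MOM groups as dimethoxymethane, while the benzyl aryl ether and the flavonol core tolerate dilute methanolic HCl.

Step 9
Reactants: 14 3'-O-benzylquercetin
Product: 15 tris(triethylammonium) 3'-O-benzylquercetin 3,7,4'-trisulfate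
Conditions: SO3·NEt3 (12 equiv), DMA, 65 °C; Et3N, precipitation with acetone/Et2O; gel filtration (aq. MeOH)
Reagents that add atoms: sulfur trioxide–triethylamine complex, CC[N+](CC)(CC)S(=O)(=O)[O-]
Why: O-Sulfonation of phenols with an amine–sulfur trioxide complex, in which the 7-OH, the 4'-OH and the enolic 3-OH react, the 5-OH is held in a six-membered hydrogen-bond chelate with the C4 carbonyl and is known to stay free in flavonoids under such conditions, and O3' cannot react because it is benzylated.

Step 10
Reactants: 15 tris(triethylammonium) 3'-O-benzylquercetin 3,7,4'-trisulfate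
Product: 17 quercetin 3,4',7-trisulfate (acid form), via tris(triethylammonium) quercetin 3,4',7-trisulfate 16 (not isolated)
Conditions: H2 (1 atm), Pd/C (10 wt % Pd), aq. MeOH, rt; filter; sulfonated polystyrene resin (H+ form), 4 °C; freeze-dry at once
Reagents that add atoms: none
Why: Catalytic hydrogenolysis cleaves the benzylic C–O bond without touching aryl sulfate salts or the tetrasubstituted C2=C3 bond, and a short cold cation exchange on the sulfonic acid resin swaps triethylammonium for protons to give the acid form drawn.

Compound list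
1 | phloroglucinol | Oc1cc(O)cc(O)c1 | starting material
2 | 3,5-bis(methoxymethoxy)phenol | Oc1cc(OCOC)cc(OCOC)c1 | intermediate
3 | 2-iodo-3,5-bis(methoxymethoxy)phenol | Oc1cc(OCOC)cc(OCOC)c1I | intermediate
4 | 3,4-dihydroxybenzaldehyde | O=Cc1ccc(O)c(O)c1 | starting material
5 | 3-hydroxy-4-(methoxymethoxy)benzaldehyde | O=Cc1ccc(OCOC)c(O)c1 | intermediate
6 | 3-(benzyloxy)-4-(methoxymethoxy)benzaldehyde | O=Cc1ccc(OCOC)c(OCc2ccccc2)c1 | intermediate
7 | 2-(benzyloxy)-4-ethynyl-1-(methoxymethoxy)benzene | C#Cc1ccc(OCOC)c(OCc2ccccc2)c1 | intermediate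
8 | carbon monoxide | [C-]#[O+] | starting material
9 | 3-[3-(benzyloxy)-4-(methoxymethoxy)phenyl]-1-[2-hydroxy-4,6-bis(methoxymethoxy)phenyl]prop-2-yn-1-one (not isolated) | O=C(C#Cc1ccc(OCOC)c(OCc2ccccc2)c1)c1c(O)cc(OCOC)cc1OCOC | intermediate
10 | (E)-3-[3-(benzyloxy)-4-(methoxymethoxy)phenyl]-3-(diethylamino)-1-[2-hydroxy-4,6-bis(methoxymethoxy)phenyl]prop-2-en-1-one (not isolated; push-pull double bond, configurationally labile) | O=C(/C=C(/N(CC)CC)c1ccc(OCOC)c(OCc2ccccc2)c1)c1c(O)cc(OCOC)cc1OCOC | intermediate
11 | 2-[3-(benzyloxy)-4-(methoxymethoxy)phenyl]-5,7-bis(methoxymethoxy)chromen-4-one | O=c1cc(-c2ccc(OCOC)c(OCc3ccccc3)c2)oc2cc(OCOC)cc(OCOC)c12 | intermediate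
12 | 2,3-epoxide of 11 (2,3-epoxyflavanone, cis-fused, racemic, one enantiomer drawn; not isolated) | O=C1[C@H]2O[C@@]2(c3ccc(OCOC)c(OCc4ccccc4)c3)Oc3cc(OCOC)cc(OCOC)c31 | intermediate
13 | 2-[3-(benzyloxy)-4-(methoxymethoxy)phenyl]-3-hydroxy-5,7-bis(methoxymethoxy)chromen-4-one | O=c1c(O)c(-c2ccc(OCOC)c(OCc3ccccc3)c2)oc2cc(OCOC)cc(OCOC)c12 | intermediate
14 | 2-[3-(benzyloxy)-4-hydroxyphenyl]-3,5,7-trihydroxychromen-4-one (3'-O-benzylquercetin) | O=c1c(O)c(-c2ccc(O)c(OCc3ccccc3)c2)oc2cc(O)cc(O)c12 | intermediate
15 | tris(triethylammonium) 3'-O-benzylquercetin 3,7,4'-trisulfate | O=c1c(OS(=O)(=O)[O-])c(-c2ccc(OS(=O)(=O)[O-])c(OCc3ccccc3)c2)oc2cc(OS(=O)(=O)[O-])cc(O)c12.CC[NH+](CC)CC.CC[NH+](CC)CC.CC[NH+](CC)CC | intermediate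
16 | tris(triethylammonium) quercetin 3,4',7-trisulfate (not isolated) | O=c1c(OS(=O)(=O)[O-])c(-c2ccc(OS(=O)(=O)[O-])c(O)c2)oc2cc(OS(=O)(=O)[O-])cc(O)c12.CC[NH+](CC)CC.CC[NH+](CC)CC.CC[NH+](CC)CC | intermediate
17 | quercetin 3,4',7-trisulfate, acid form (5-hydroxy-2-[3-hydroxy-4-(sulfooxy)phenyl]-4-oxochromene-3,7-diyl bis(hydrogen sulfate)) | O=c1c(OS(=O)(=O)O)c(-c2ccc(OS(=O)(=O)O)c(O)c2)oc2cc(OS(=O)(=O)O)cc(O)c12 | target

Total step count: 10
Longest linear sequence: 8 steps (steps 3 to 10, from 4)

Steps most likely to fail

Step 6. The C–I bond of 3 is electron-rich and flanked on both sides, so oxidative addition may be slow. Three processes could then take over: reductive loss of iodine, coupling without CO uptake followed by furan closure, or interception of the acylpalladium species by diethylamine. The fallback sets out from 2 and 7 and returns at 9. It brings in the carbonyl carbon as formaldehyde instead of CO. Magnesium-mediated ortho-formylation of 2 (MgCl2, Et3N, paraformaldehyde, MeCN, reflux; Casnati–Skattebøl reaction) should give 2-hydroxy-4,6-bis(methoxymethoxy)benzaldehyde F1, the two ortho sites being equivalent. Its sodium phenoxide (NaH, THF) is treated with the lithium acetylide of 7 (n-BuLi, THF, −78 °C) to give the racemic propargylic alcohol F2. MnO2 in CH2Cl2 oxidises this to ynone 9, which warm Et2NH in EtOH carries through 10 to 11.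

Step 9. Sulfation may stop short at the hindered O3 or O4', or creep onto the chelated 5-OH under forcing. It may also be undone by acid-promoted desulfation while a polyanionic mixture is being purified. The fallback sets out from 14 and returns at 15. It introduces sulfate in masked, neutral form. 2,2,2-Trichloroethyl chlorosulfate (3.3 equiv), Et3N and DMAP in THF at 0 °C should give 3'-O-benzylquercetin 3,7,4'-tris(2,2,2-trichloroethyl sulfate) F3, which can be freed on silica gel from under- or over-sulfated material. Zinc dust and HCO2NH4 in MeOH then cleave the trichloroethyl groups by reductive fragmentation to triammonium 3'-O-benzylquercetin 3,7,4'-trisulfate F4. Passage over a cation-exchange resin loaded with triethylammonium gives 15.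

Step 7. DMDO may attack the electron-rich rings or the benzylic C–H bonds faster than the deactivated enone bond, and conversion may stall. The acid used for epoxide opening may also start to strip MOM groups, which is harmless because step 8 removes them. The fallback sets out from 11 and returns at 13. It puts oxygen on C3 by metalation rather than epoxidation. LDA in THF at −78 °C removes H3, the most acidic C–H of the flavone. B(OMe)3 traps the anion as the dimethyl flavon-3-ylboronate F5, and H2O2/AcOH oxidises the C–B bond to give 13.

Further compounds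
F1 | step 6 | 2-hydroxy-4,6-bis(methoxymethoxy)benzaldehyde | O=Cc1c(O)cc(OCOC)cc1OCOC
F2 | step 6 | racemic 3-[3-(benzyloxy)-4-(methoxymethoxy)phenyl]-1-[2-hydroxy-4,6-bis(methoxymethoxy)phenyl]prop-2-yn-1-ol | OC(C#Cc1ccc(OCOC)c(OCc2ccccc2)c1)c1c(O)cc(OCOC)cc1OCOC
F3 | step 9 | 3'-O-benzylquercetin 3,7,4'-tris(2,2,2-trichloroethyl sulfate) | O=c1c(OS(=O)(=O)OCC(Cl)(Cl)Cl)c(-c2ccc(OS(=O)(=O)OCC(Cl)(Cl)Cl)c(OCc3ccccc3)c2)oc2cc(OS(=O)(=O)OCC(Cl)(Cl)Cl)cc(O)c12
F4 | step 9 | triammonium 3'-O-benzylquercetin 3,7,4'-trisulfate | O=c1c(OS(=O)(=O)[O-])c(-c2ccc(OS(=O)(=O)[O-])c(OCc3ccccc3)c2)oc2cc(OS(=O)(=O)[O-])cc(O)c12.[NH4+].[NH4+].[NH4+]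
F5 | step 7 | dimethyl {2-[3-(benzyloxy)-4-(methoxymethoxy)phenyl]-5,7-bis(methoxymethoxy)-4-oxochromen-3-yl}boronate | COB(OC)c1c(-c2ccc(OCOC)c(OCc3ccccc3)c2)oc2cc(OCOC)cc(OCOC)c2c1=O
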